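**Retrosynthetic overview**
1. Target 20 is cut at C1–C13' (with the H shift C9→C11'). This is an Alder-ene union of two C15 germacranolides, enophile 17 and ene donor 18, and it forms no ring.
2. Both halves come from one monomer 15 by C–O bond formation. An oxygen-ene reaction at C1 makes C1'–O and the 9'Z alkene (17). A Mitsunobu reaction re-forms C6–O with inversion (18).
3. In 15 the ten-membered ring is closed at C6–C7 by Nozaki–Hiyama allylation of the bromomethylbutenolide enal 13.
4. The butenolide of 13 is built on the C8–O bond made by L-proline aminoxylation of aldehyde 5, the only source of chirality. Methyl propiolate 6 supplies C11–C13.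
5. Aldehyde 5 comes from (2E,6E)-farnesol 1, which brings both E-alkenes. Ring order: γ-lactone first, then the carbocycle, made once and used twice.

Assumption: germacranolide numbering is used (C1–C15, lactone C12 on O–C8, primed locants for the half with the saturated lactone), and the opposite configurations at C6 and C6' in the given SMILES are taken as intended.

Step 1
Reactants: 1 (2E,6E)-farnesol
Product: 3 (2E,6E)-10,11-epoxyfarnesol (racemic), via bromohydrin 2 (not isolated)
Conditions: NBS, THF/H2O, 0 °C; then K2CO3, MeOH, rt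
Reagents that add atoms: water O
Why: Terminal-selective bromohydrin formation followed by Williamson-type epoxide closure works because in aqueous THF only the terminal trisubstituted alkene is exposed to NBS, and the new stereocentre does not matter because it is cleaved in step 2.

Step 2
Reactants: 3 (2E,6E)-10,11-epoxyfarnesol
Product: 5 (4E,8E)-10-hydroxy-4,8-dimethyldeca-4,8-dienal, via triol 4 (not isolated)
Conditions: H5IO6, THF/H2O, 0 °C
Reagents that add atoms: none
Why: Epoxide hydrolysis and Malaprade glycol cleavage remove three carbons as acetone and leave both E-alkenes and the allylic alcohol untouched, with no stereocentre formed.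

Step 3
Reactants: 5 (4E,8E)-10-hydroxy-4,8-dimethyldeca-4,8-dienal; 6 methyl propiolate
Product: 9 methyl (4R,6E,10E)-4-(anilinooxy)-3,12-dihydroxy-6,10-dimethyl-2-methylidenedodeca-6,10-dienoate (C3 epimers), via aminooxy aldehyde 7 (not isolated), via vinylalane 8 (not isolated)
Conditions: PhNO, L-proline (20 mol%), CHCl3, 4 °C; then 8 (from 6, iBu2AlH, HMPA, THF, 0 °C; 4 equiv), −78 °C; then H2O
Reagents that add atoms: nitrosobenzene O=Nc1ccccc1
Why: Organocatalytic α-aminoxylation (enamine catalysis) forms the C8–O bond on the face fixed by the hydrogen bond from the proline carboxyl to the nitroso nitrogen (8R with L-proline), and the labile aldehyde is trapped at once by vinylalumination (a Morita–Baylis–Hillman-type adduct) whose C7 carbinol configuration is erased in step 6.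

Step 4
Reactants: 9 methyl (4R,6E,10E)-4-(anilinooxy)-3,12-dihydroxy-6,10-dimethyl-2-methylidenedodeca-6,10-dienoate
Product: 11 (5R)-4-hydroxy-5-[(2E,6E)-8-hydroxy-2,6-dimethylocta-2,6-dienyl]-3-methylideneoxolan-2-one (C4 epimers), via triol ester 10 (not isolated)
Conditions: Zn, AcOH/THF, rt
Reagents that add atoms: none
Why: Reductive N–O cleavage frees the C8 hydroxyl, which lactonises onto the acrylate ester (γ-lactone favoured over the β-lactone from O7) without touching C8.

Step 5
Reactants: 11 (5R)-4-hydroxy-5-[(2E,6E)-8-hydroxy-2,6-dimethylocta-2,6-dienyl]-3-methylideneoxolan-2-one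
Product: 12 (2E,6E)-8-[(2R)-3-hydroxy-4-methylidene-5-oxooxolan-2-yl]-3,7-dimethylocta-2,6-dienal
Conditions: TEMPO (10 mol%), PhI(OAc)2, CH2Cl2, rt
Reagents that add atoms: none
Why: Oxoammonium (TEMPO) oxidation is selective for the primary allylic alcohol over the hindered secondary C7 carbinol and does not isomerise the E-enal.

Step 6
Reactants: 12 (2E,6E)-8-[(2R)-3-hydroxy-4-methylidene-5-oxooxolan-2-yl]-3,7-dimethylocta-2,6-dienal
Product: 13 (2E,6E)-8-[(2R)-4-(bromomethyl)-5-oxo-2,5-dihydrofuran-2-yl]-3,7-dimethylocta-2,6-dienal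
Conditions: PBr3 (0.4 equiv), Et2O, −10 °C
Reagents that add atoms: phosphorus tribromide BrP(Br)Br
Why: In this SN2' bromination of a cyclic Morita–Baylis–Hillman alcohol, bromide enters at C13 and the alkene moves into the ring, giving the conjugated butenolide and leaving C8 untouched.

Step 7
Reactants: 13 (2E,6E)-8-[(2R)-4-(bromomethyl)-5-oxo-2,5-dihydrofuran-2-yl]-3,7-dimethylocta-2,6-dienal
Product: 15 (6S,7R,8R)-6-hydroxygermacra-1(10)E,4E,11(13)-trien-12,8-olide, via allylchromium dichloride 14 (not isolated)
Conditions: CrCl2 (8 equiv), THF, 2 mM, syringe pump, rt; then H2O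
Reagents that add atoms: none
Why: In this Nozaki–Hiyama allylation, divalent chromium converts the allylic bromide into 14, which adds through C7 to the enal in a chair transition state anti to the C9 chain (7,8-trans lactone, 7R), and the ring-locked E-like allyl unit gives 6,7-anti topicity (6S).

Step 8
Reactants: 15 (6S,7R,8R)-6-hydroxygermacra-1(10)E,4E,11(13)-trien-12,8-olide
Product: 17 (1R,6S,7R,8R)-1,6-dihydroxygermacra-4E,9Z,11(13)-trien-12,8-olide, via allylic hydroperoxide 16 (not isolated)
Conditions: O2, methylene blue (1 mol%), hν, CH2Cl2/MeOH, −20 °C; then PPh3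
Reagents that add atoms: dioxygen O=O
Why: In this Schenck ene reaction singlet oxygen attacks the outer face of the strained, most electron-rich C1=C10 alkene (C4=C5 is deactivated by the allylic oxygen and C11=C13 by the carbonyl) and takes H-9 suprafacially in the rotamer that keeps H-8 in the plane of the new alkene, which forms C1–O cis to O-8 (1R) and the 9Z alkene, and the 10(14)-ene regioisomer is separated after PPh3 reduction.

Step 9
Reactants: 15 (6S,7R,8R)-6-hydroxygermacra-1(10)E,4E,11(13)-trien-12,8-olide
Product: 18 (6R,7S,8R)-6-formyloxygermacra-1(10)E,4E,11(13)-trien-12,8-olide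
Conditions: HCO2H, PPh3, DIAD, toluene, 0 °C
Reagents that add atoms: formic acid O=CO
Why: In this Mitsunobu reaction the only hydroxyl is activated and displaced by the small formate nucleophile in an SN2 process, so the C6–O bond is re-formed with inversion (6S to 6R; the C7 descriptor changes only through CIP ranking), giving the C6-epimeric half from the same monomer.

Step 10
Reactants: 17 (1R,6S,7R,8R)-1,6-dihydroxygermacra-4E,9Z,11(13)-trien-12,8-olide (4 equiv, excess recovered); 18 (6R,7S,8R)-6-formyloxygermacra-1(10)E,4E,11(13)-trien-12,8-olide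
Product: 20 target dimer CNP0307352.2, via dimer formate 19 (not isolated)
Conditions: N,N'-bis[3,5-bis(trifluoromethyl)phenyl]thiourea (20 mol%), BHT, CH2Cl2/THF, 1.2 GPa, 35 °C, 96 h; then aq. KHCO3, MeOH, 0 °C
Reagents that add atoms: none
Why: Proposed new method: an intermolecular Alder-ene union that has not been shown for an α-methylene-γ-butyrolactone enophile or an (E)-cyclodecene donor; the only strained electron-rich alkene present (C1=C10 of 18) bonds through C1 to the exocyclic C13' of 17 while H-9 on the same outer face moves to C11' in one suprafacial six-electron transition state, helped by release of E-alkene strain, by acid-free LUMO lowering through double hydrogen bonding of the thiourea to the lactone carbonyl (so no cationic transannular cyclisation) and by the large negative activation volume at 1.2 GPa; the rotamer that keeps H-8 in the plane of the nascent alkene (least A1,3 strain) gives the 9Z alkene and C1 (S) cis to O-8, hydrogen reaches C11' anti to the pseudo-axial H-7' (the face used in hydride and Michael additions to trans-fused methylene lactones) to give the all-trans 11'S lactone, excess 17 outcompetes the enophile of 18, the closest known reactions are thermal, high-pressure and Lewis acid promoted Alder-ene reactions of acrylates with trisubstituted alkenes, and the labile formate is then hydrolysed by KHCO3.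

**Compound list**
1 | (2E,6E)-farnesol | CC(C)=CCC/C(C)=C/CC/C(C)=C/CO | starting material
2 | (2E,6E)-10-bromo-3,7,11-trimethyldodeca-2,6-diene-1,11-diol (racemic) | CC(C)(O)C(Br)CC/C(C)=C/CC/C(C)=C/CO | intermediate
3 | (2E,6E)-10,11-epoxyfarnesol (racemic) | CC1(C)OC1CC/C(C)=C/CC/C(C)=C/CO | intermediate
4 | (2E,6E)-3,7,11-trimethyldodeca-2,6-diene-1,10,11-triol (racemic) | CC(C)(O)C(O)CC/C(C)=C/CC/C(C)=C/CO | intermediate
5 | (4E,8E)-10-hydroxy-4,8-dimethyldeca-4,8-dienal | O=CCC/C(C)=C/CC/C(C)=C/CO | intermediate
6 | methyl propiolate | C#CC(=O)OC | starting material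
7 | (2R,4E,8E)-2-(anilinooxy)-10-hydroxy-4,8-dimethyldeca-4,8-dienal | O=C[C@H](ONc1ccccc1)C/C(C)=C/CC/C(C)=C/CO | intermediate
8 | methyl 2-(diisobutylalumanyl)prop-2-enoate | C=C([Al](CC(C)C)CC(C)C)C(=O)OC | intermediate
9 | methyl (4R,6E,10E)-4-(anilinooxy)-3,12-dihydroxy-6,10-dimethyl-2-methylidenedodeca-6,10-dienoate (C3 epimers) | C=C(C(=O)OC)C(O)[C@H](ONc1ccccc1)C/C(C)=C/CC/C(C)=C/CO | intermediate
10 | methyl (4R,6E,10E)-3,4,12-trihydroxy-6,10-dimethyl-2-methylidenedodeca-6,10-dienoate (C3 epimers) | C=C(C(=O)OC)C(O)[C@H](O)C/C(C)=C/CC/C(C)=C/CO | intermediate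
11 | (5R)-4-hydroxy-5-[(2E,6E)-8-hydroxy-2,6-dimethylocta-2,6-dienyl]-3-methylideneoxolan-2-one (C4 epimers) | C=C1C(=O)O[C@H](C/C(C)=C/CC/C(C)=C/CO)C1O | intermediate
12 | (2E,6E)-8-[(2R)-3-hydroxy-4-methylidene-5-oxooxolan-2-yl]-3,7-dimethylocta-2,6-dienal | C=C1C(=O)O[C@H](C/C(C)=C/CC/C(C)=C/C=O)C1O | intermediate
13 | (2E,6E)-8-[(2R)-4-(bromomethyl)-5-oxo-2,5-dihydrofuran-2-yl]-3,7-dimethylocta-2,6-dienal | O=C1O[C@H](C/C(C)=C/CC/C(C)=C/C=O)C=C1CBr | intermediate
14 | allylchromium dichloride derived from 13 (CrCl2 unit in place of Br) | O=C1O[C@H](C/C(C)=C/CC/C(C)=C/C=O)C=C1C[Cr](Cl)Cl | intermediate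
15 | (6S,7R,8R)-6-hydroxygermacra-1(10)E,4E,11(13)-trien-12,8-olide | C=C1C(=O)O[C@@H]2C/C(C)=C/CC/C(C)=C/[C@H](O)[C@@H]12 | intermediate
16 | (1R,6S,7R,8R)-1-hydroperoxy-6-hydroxygermacra-4E,9Z,11(13)-trien-12,8-olide | C=C1C(=O)O[C@@H]2/C=C(/C)[C@H](OO)CC/C(C)=C/[C@H](O)[C@@H]12 | intermediate
17 | (1R,6S,7R,8R)-1,6-dihydroxygermacra-4E,9Z,11(13)-trien-12,8-olide | C=C1C(=O)O[C@@H]2/C=C(/C)[C@H](O)CC/C(C)=C/[C@H](O)[C@@H]12 | intermediate
18 | (6R,7S,8R)-6-formyloxygermacra-1(10)E,4E,11(13)-trien-12,8-olide | C=C1C(=O)O[C@@H]2C/C(C)=C/CC/C(C)=C/[C@@H](OC=O)[C@@H]12 | intermediate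
19 | 6-O-formate of the target (1S,6R,7R,8R; 1'R,6'S,7'R,8'R,11'S) | C=C1C(=O)O[C@@H]2/C=C(/C)[C@H](C[C@@H]3C(=O)O[C@@H]4/C=C(/C)[C@H](O)CC/C(C)=C/[C@H](O)[C@@H]34)CC/C(C)=C/[C@@H](OC=O)[C@@H]12 | intermediate
20 | CNP0307352.2: C1–C13'-linked dimer, half A (1S,6R,7R,8R)-6-hydroxygermacra-4E,9Z,11(13)-trien-12,8-olide, half B (1'R,6'S,7'R,8'R,11'S)-1',6'-dihydroxygermacra-4'E,9'Z-dien-12',8'-olide | C=C1C(=O)O[C@@H]2/C=C(/C)[C@H](C[C@@H]3C(=O)O[C@@H]4/C=C(/C)[C@H](O)CC/C(C)=C/[C@H](O)[C@@H]34)CC/C(C)=C/[C@@H](O)[C@@H]12 | target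

**Totals:** 10 steps in all. The longest linear sequence is 9 steps (steps 1–7, then 8 or 9, then 10).

**Three steps most likely to fail**

1. **The new ene union (step 10).** It may be too slow. It may transfer a C14 hydrogen and give the 10(14)-ene isomer. It may also give self-adducts of 18.
   - The fallback is a Giese radical addition, which is known chemistry. It sets out from 18, with 17 as the partner.
   - Schenck photooxygenation of 18, as in step 8, gives the allylic hydroperoxide F1.
   - PPh3 reduces it to the allylic alcohol F2.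
   - An Appel reaction (CBr4, PPh3) gives the allylic bromide F3. Its C1 configuration and any allylic transposition are irrelevant, because both isomers give the same allyl radical.
   - (Me3Si)3SiH, Et3B and air with excess 17 then add the macrocyclic allyl radical through its outer face at C1 to C13'. The silane delivers hydrogen to C11' anti to H-7'.
   - The sequence comes back to the route at 19.

2. **The oxygen-ene reaction (step 8).** The cis effect of singlet oxygen favours abstraction from the C14 methyl, so the 9Z isomer may be the minor product.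
   - The fallback is epoxidation followed by eliminative opening. It sets out from 15.
   - m-CPBA (CH2Cl2, −20 °C) epoxidises the same outer face of C1=C10 to give the (1R,10R)-epoxide F4.
   - Diethylaluminium 2,2,6,6-tetramethylpiperidide (toluene, 0 °C, excess to cover the free hydroxyl) isomerises it by syn elimination. This reagent removes the proton of the alkyl group syn to the epoxide hydrogen, which here is H-9.
   - The sequence comes back at 17.

3. **The Mitsunobu inversion (step 9).** Backside attack at a ring carbon of a ten-membered ring may be blocked, and SN2' attack or elimination can compete.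
   - The fallback sets C6 during ring closure instead of inverting it. It sets out from 13.
   - (Bu3Sn)2 and Pd(PPh3)4 in THF give the allylstannane F5.
   - BF3·OEt2 (CH2Cl2, −78 °C, high dilution) closes the ring through an open antiperiplanar transition state. This mode is syn-selective and gives the (6R)-alcohol F6.
   - Formic acetic anhydride and pyridine convert F6 into the formate.
   - The sequence comes back at 18.

**Further compounds**
F1 | step 10 | (1R,6R,7R,8R)-6-formyloxy-1-hydroperoxygermacra-4E,9Z,11(13)-trien-12,8-olide | C=C1C(=O)O[C@@H]2/C=C(/C)[C@H](OO)CC/C(C)=C/[C@@H](OC=O)[C@@H]12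
F2 | step 10 | (1R,6R,7R,8R)-6-formyloxy-1-hydroxygermacra-4E,9Z,11(13)-trien-12,8-olide | C=C1C(=O)O[C@@H]2/C=C(/C)[C@H](O)CC/C(C)=C/[C@@H](OC=O)[C@@H]12
F3 | step 10 | (6R,7R,8R)-1-bromo-6-formyloxygermacra-4E,9Z,11(13)-trien-12,8-olide (C1 epimers) | C=C1C(=O)O[C@@H]2/C=C(/C)C(Br)CC/C(C)=C/[C@@H](OC=O)[C@@H]12
F4 | step 8 | (1R,6S,7R,8R,10R)-1,10-epoxy-6-hydroxygermacra-4E,11(13)-dien-12,8-olide | C=C1C(=O)O[C@@H]2C[C@@]3(C)O[C@@H]3CC/C(C)=C/[C@H](O)[C@@H]12
F5 | step 9 | (2E,6E)-3,7-dimethyl-8-[(2R)-5-oxo-4-(tributylstannylmethyl)-2,5-dihydrofuran-2-yl]octa-2,6-dienal | O=C1O[C@H](C/C(C)=C/CC/C(C)=C/C=O)C=C1C[Sn](CCCC)(CCCC)CCCC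
F6 | step 9 | (6R,7R,8R)-6-hydroxygermacra-1(10)E,4E,11(13)-trien-12,8-olide | C=C1C(=O)O[C@@H]2C/C(C)=C/CC/C(C)=C/[C@@H](O)[C@@H]12
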